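## Analysis of the target

The target (C29H26N2O4) is a fully substituted 1,4-benzoquinone; with the ring numbered C1(=O), C2(OMe), C3, C4(=O), C5(OMe), C6, carbon C3 carries an unsubstituted 1H-indol-3-yl group (indole A) and C6 carries a 1H-indol-3-yl group whose own C2 bears a 2-methylbut-3-en-2-yl (1,1-dimethylallyl) group (indole B). There is no stereocentre; rotation about the bond from C6 to indole B is hindered, but no axial configuration is specified and none is controlled. The ring is made of two O=C–C(aryl)=C(OMe) units joined head to tail, and the two halves differ only by the tert-alkyl group at C2 of indole B, which also makes the C6–indole bond the most hindered bond of the molecule. The quinone is reducible and electrophilic, and its methoxy groups are exchangeable vinylogous esters. The two free N–H indoles are oxidisable, and the terminal vinyl group on a quaternary carbon does not tolerate strong acid, electrophilic halogen or aryl-palladium intermediates. The feature that invites the strategy: the four contiguous ring atoms C4(=O)–C5(OMe)=C6(aryl)–C1(=O) have the substitution pattern of a 3-aryl-4-methoxycyclobutene-1,2-dione, and C2(OMe)=C3(aryl) is an aryl enol ether, so that the quinone ring is a four-carbon squarate unit plus a two-carbon unit. The difficulty lies in filling all six positions of one ring with the aryl groups para (not meta), in making the hindered C6–indole bond, and in handling the quinone/hydroquinone redox level next to two indoles.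

## Retrosynthetic reasoning

**19 to 18.** The last operation only frees the two indole nitrogens. Both carry a tert-butoxycarbonyl group in 18 because the carbanion chemistry before it needs nitrogen atoms without an acidic N–H and with reduced donor strength.

**18 to 15 (key disconnection).** The quinone ring is cut at C1–C2, and C1 is reconnected to C4 to give a four-membered ring. Quinone 18 is the oxidation product of hydroquinone 17. Hydroquinone 17 is the aromatic tautomer of the 6π-electrocyclisation product of dienylketene 16, and 16 is what a cyclobutenone opens to. The precursor is therefore the 4-alkenyl-4-hydroxycyclobutenone 15. This cut is chosen because it builds the hexasubstituted ring itself, with every substituent placed by the connectivity of 15 and not by the selectivity of an attack on a quinone. Ring strain pays for the step, and the oxidation level comes out as a hydroquinone that a mild oxidant converts to the quinone.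

**15 to 9 and 14.** The bond C3–C4 is cut, a carbonyl addition in the forward sense. Cyclobutenedione 9 holds C4, C5, C6 and C1 with the methoxy group and indole B in place. Vinyllithium 14 holds C3 with indole A and C2 with its methoxy group. The forward reaction has to pick the ketone of 9 that lies next to the methoxy-bearing carbon. That ketone is not part of the vinylogous ester and is remote from the bulky indole B. Vinyllithium 14 comes from vinyl bromide 13 by halogen–metal exchange.

**9 to 5 and 6.** The bond between C6 and C3 of indole B is cut. The hindered bond is thus made early, on a small and very electrophilic partner, by substitution of one chloride of 6 by the nucleophilic C3 of 5 (giving 7). Exchange of the second chloride for methoxide gives 8, and N-acylation gives 9.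

**5 to 1 and 2.** Indole B is cut at its C2–C3 bond and at the amide bond. The quaternary carbon with its vinyl group is bought as acid 1. Amide 4 (through acid chloride 3) closes to the indole by attack of the benzylic carbanion on the amide carbonyl. This sets the tert-alkyl group at C2 without any allylation chemistry.

**13 to 10.** The C(Br)=C(OMe) unit is cut back to enol ether 11 (through dibromide 12), and 11 to aldehyde 10 by a one-carbon olefination.

## Alternatives that were turned down

**Alternative 1: (textbook) both indole–quinone bonds on a preformed quinone.**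
- Disconnection: C3–indole A and C6–indole B, with the six-membered ring bought.
- Forward key step: acid-promoted conjugate addition of 1H-indole A2 to 2,5-dichloro-1,4-benzoquinone A1 with re-oxidation gives the monoadduct A3. A second addition, of 5, gives the dichloride A4, and exchange of both chlorides for methoxide gives 19.
- Why turned down: this is the shortest route on paper. The second C–C bond, however, must be made by the more hindered nucleophile 5 at a carbon of A3 flanked by C=O and C–Cl, on a quinone already deactivated by the donor indole A. Attack at the chlorine-bearing carbons and double addition of A2 to A1 compete. Each bond needs its own re-oxidation, and the methoxy groups only arrive by a late exchange. It is also the route drawn first, and no step in it builds any part of the core.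

**Alternative 2: biomimetic head-to-tail double Claisen condensation.**
- Disconnection: C3–C4 and C6–C1.
- Forward key step: base-mediated cross-condensation of methyl 3-(1H-indol-3-yl)-2-oxopropanoate A5 with methyl 3-[2-(2-methylbut-3-en-2-yl)-1H-indol-3-yl]-2-oxopropanoate A6 gives the dihydroxyquinone A7. O-methylation then gives 19.
- Why turned down: A5 and A6 are each both donor (CH2) and acceptor (ester), and nothing in the structures tells them apart. Three quinones must form, and the hindered A6 is the poorer partner in both roles, so the homodimer of A5 should dominate. The stabilised 2-oxo ester enolates are weak nucleophiles that prefer the ketone (aldol) to the ester. A6 needs several steps from 5, and a separate methylation follows.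

**Alternative 3: both indole rings built last by double Larock heteroannulation.**
- Disconnection: C3–C3a and N1–C2 of each indole.
- Forward key step: the dialkyne A8 reacts with two equivalents of 2-iodoaniline A9 under Pd(OAc)2 catalysis to give the bis-indole A10. Desilylation and oxidative demethylation of the tetramethoxyarene then give 19.
- Why turned down: the aryl-palladium intermediate formed from A9 has an open Heck pathway to the terminal vinyl group of A8. Both alkynes are flanked by a di-ortho-substituted arene, and one also by a quaternary carbon. A8 needs two different alkynylations of a symmetric dihalide and a non-commercial enyne. The end-game is an oxidation with (NH4)2Ce(NO3)6 in the presence of two free indoles. The route is longer, and the quinone ring is again bought, not built.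

Key step: step 8

## Route

Remark on the chemistry: the enol ether geometry of 11, 13, 14 and 15 and the carbinol centre of 15 are of no consequence, because these carbons become sp2 ring atoms of the quinone. 11 and 13 are carried as E/Z mixtures and 15 as a racemic E/Z mixture. Compounds 1, 2, 6 and 10 are taken as catalogue compounds.

**Step 1**
Reactants: 1 2,2-dimethylbut-3-enoic acid; 2 2-methylaniline
Product: 4 2,2-dimethyl-N-(2-methylphenyl)but-3-enamide, via acid chloride 3 (not isolated)
Conditions: (COCl)2, DMF (cat.), CH2Cl2, 0 °C → rt; then 2, Et3N, CH2Cl2, 0 °C → rt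
Reagents that add atoms: none
Why: Standard acid chloride formation and N-acylation of an aniline; the quaternary α-carbon cannot enolise or form a ketene, so the hindered acyl chloride reacts cleanly.

**Step 2**
Reactants: 4 2,2-dimethyl-N-(2-methylphenyl)but-3-enamide
Product: 5 2-(2-methylbut-3-en-2-yl)-1H-indole
Conditions: n-BuLi (3 equiv), THF, −20 °C → rt; then H2O
Reagents that add atoms: none
Why: Madelung indole synthesis in its organolithium variant: the N,C-dilithiated anilide closes the C2–C3 bond by attack of the benzylic carbanion on the non-enolisable amide carbonyl and aromatises by loss of LiOH, as known for the pivalamide that gives 2-tert-butylindole. The isolated vinyl group is inert to n-BuLi.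

**Step 3**
Reactants: 5 2-(2-methylbut-3-en-2-yl)-1H-indole; 6 3,4-dichlorocyclobut-3-ene-1,2-dione
Product: 8 3-methoxy-4-[2-(2-methylbut-3-en-2-yl)-1H-indol-3-yl]cyclobut-3-ene-1,2-dione, via chloro dione 7 (not isolated)
Conditions: 6 (1.1 equiv), CH2Cl2, 0 °C → rt; then MeOH, Et3N, 0 °C
Reagents that add atoms: methanol, CO
Why: Vinylogous Friedel–Crafts acylation: indole C3 adds to the chlorine-bearing carbon of the vinylogous acid chloride and chloride is lost, without Lewis acid. The donor indole then deactivates the second chloride, so a second arylation does not follow and the chloride is exchanged only by methanol and base.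

**Step 4**
Reactants: 8 3-methoxy-4-[2-(2-methylbut-3-en-2-yl)-1H-indol-3-yl]cyclobut-3-ene-1,2-dione
Product: 9 tert-butyl 3-(2-methoxy-3,4-dioxocyclobut-1-en-1-yl)-2-(2-methylbut-3-en-2-yl)-1H-indole-1-carboxylate
Conditions: Boc2O, DMAP (cat.), MeCN, rt
Reagents that add atoms: di-tert-butyl dicarbonate, CC(C)(C)OC(=O)OC(=O)OC(C)(C)C
Why: DMAP-catalysed N-acylation of an indole whose N–H is acidified by the dione (a vinylogous imide). The carbamate removes the acidic proton and damps the donor strength of indole B, which the regioselectivity of step 7 needs.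

**Step 5**
Reactants: 10 tert-butyl 3-formyl-1H-indole-1-carboxylate
Product: 11 tert-butyl 3-(2-methoxyethenyl)-1H-indole-1-carboxylate (E/Z mixture)
Conditions: Ph3P(CH2OMe)Cl, NaN(SiMe3)2, THF, 0 °C; then 10, −78 °C → rt
Reagents that add atoms: (methoxymethyl)triphenylphosphonium chloride, COC[P+](c1ccccc1)(c1ccccc1)c1ccccc1.[Cl-]
Why: Wittig methoxymethylenation of an N-acyl indole-3-carbaldehyde. The ylide is preformed with a non-nucleophilic amide base so that no alkoxide is present to attack the carbamate.

**Step 6**
Reactants: 11 tert-butyl 3-(2-methoxyethenyl)-1H-indole-1-carboxylate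
Product: 13 tert-butyl 3-(1-bromo-2-methoxyethenyl)-1H-indole-1-carboxylate (E/Z mixture), via dibromide 12 (not isolated)
Conditions: Br2 (1.0 equiv), CH2Cl2, −78 °C; then i-Pr2NEt, −78 °C → rt
Reagents that add atoms: bromine, BrBr
Why: Bromination–dehydrobromination of an enol ether. The enol ether is far more nucleophilic than the N-acyl indole ring. From 12 the labile α-bromo ether bromide and the acidic benzylic proton are lost, which leaves the bromine on the indole-bearing carbon.

**Step 7**
Reactants: 13 tert-butyl 3-(1-bromo-2-methoxyethenyl)-1H-indole-1-carboxylate; 9 tert-butyl 3-(2-methoxy-3,4-dioxocyclobut-1-en-1-yl)-2-(2-methylbut-3-en-2-yl)-1H-indole-1-carboxylate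
Product: 15 tert-butyl 3-(3-{1-[1-(tert-butoxycarbonyl)-1H-indol-3-yl]-2-methoxyethenyl}-3-hydroxy-2-methoxy-4-oxocyclobut-1-en-1-yl)-2-(2-methylbut-3-en-2-yl)-1H-indole-1-carboxylate (racemic, E/Z mixture), via vinyllithium 14 (not isolated)
Conditions: 13, t-BuLi (2.0 equiv), THF–Et2O, −90 °C, 5 min; then 9, −90 → −78 °C; AcOH, −78 °C
Reagents that add atoms: none
Why: Bromine–lithium exchange and 1,2-addition to a 3-alkoxy-4-arylcyclobutenedione. Organolithiums are known to attack the ketone next to the alkoxy-bearing carbon, which is not part of the vinylogous ester, and here that ketone is also the one remote from the bulky indole B. The low temperature suppresses loss of LiOMe from 14 and proton transfer from the indole C2–H.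

**Step 8**
Reactants: 15 tert-butyl 3-(3-{1-[1-(tert-butoxycarbonyl)-1H-indol-3-yl]-2-methoxyethenyl}-3-hydroxy-2-methoxy-4-oxocyclobut-1-en-1-yl)-2-(2-methylbut-3-en-2-yl)-1H-indole-1-carboxylate
Product: 18 tert-butyl 3-{4-[1-(tert-butoxycarbonyl)-1H-indol-3-yl]-2,5-dimethoxy-3,6-dioxocyclohexa-1,4-dien-1-yl}-2-(2-methylbut-3-en-2-yl)-1H-indole-1-carboxylate, via dienylketene 16 (not isolated), via hydroquinone 17 (not isolated)
Conditions: PhMe (degassed, 0.02 M), 110 °C; then Ag2O, rt
Reagents that add atoms: none
Why: Heating opens the strained cyclobutenone of 15 by conrotatory 4π-electrocyclic cleavage of the bond between the carbonyl carbon (C1 of the target) and the carbinol carbon (C4) to give dienylketene 16. The hydroxyl, the strongest donor on the breaking bond, rotates outward, so the alkenyl group ends up cis to the ketene. 16 then closes the six-membered carbocycle by thermal 6π-electrocyclisation between the ketene carbon and the methoxy-bearing enol ether carbon (bond C1–C2), and the resulting cyclohexadienone enolises to the aromatic hydroquinone 17. Ag2O oxidises 17 to quinone 18 under neutral conditions that leave the carbamates, the indoles and the vinyl group untouched. The closest known reaction type is the thermal ring expansion of 4-alkenyl-4-hydroxycyclobutenones to hydroquinones and quinones, the vinylketene variant of the Moore rearrangement. No stereocentre is formed, and the carbinol centre and the enol ether geometry of 15 are erased on aromatisation. The step needs torquoselectivity (hydroxyl outward) and periselectivity (6π closure, not capture of the ketene by the hydroxyl), and both follow from the donor-outward preference, which holds the hydroxyl away from the ketene and the enol ether next to it. The para relation of the two indoles and of the two methoxy groups is fixed by the connectivity of 15 and cannot scramble.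

**Step 9**
Reactants: 18 tert-butyl 3-{4-[1-(tert-butoxycarbonyl)-1H-indol-3-yl]-2,5-dimethoxy-3,6-dioxocyclohexa-1,4-dien-1-yl}-2-(2-methylbut-3-en-2-yl)-1H-indole-1-carboxylate
Product: 19 2,5-dimethoxy-3-(1H-indol-3-yl)-6-[2-(2-methylbut-3-en-2-yl)-1H-indol-3-yl]cyclohexa-2,5-diene-1,4-dione (target)
Conditions: NaOMe (2.5 equiv), MeOH–THF, 0 °C → rt; then AcOH
Reagents that add atoms: none
Why: Methanolysis of N-acyl indoles, made easy here because the quinonyl-substituted indolide is a good leaving group. Attack of methoxide at the methoxy-bearing ring carbons is a degenerate exchange, and the fully substituted quinone offers no position for conjugate addition.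

## Compound list

1 | 2,2-dimethylbut-3-enoic acid | C=CC(C)(C)C(=O)O | starting material
2 | 2-methylaniline | Cc1ccccc1N | starting material
3 | 2,2-dimethylbut-3-enoyl chloride | C=CC(C)(C)C(=O)Cl | intermediate
4 | 2,2-dimethyl-N-(2-methylphenyl)but-3-enamide | C=CC(C)(C)C(=O)Nc1ccccc1C | intermediate
5 | 2-(2-methylbut-3-en-2-yl)-1H-indole | C=CC(C)(C)c1cc2ccccc2[nH]1 | intermediate
6 | 3,4-dichlorocyclobut-3-ene-1,2-dione | O=C1C(Cl)=C(Cl)C1=O | starting material
7 | 3-chloro-4-[2-(2-methylbut-3-en-2-yl)-1H-indol-3-yl]cyclobut-3-ene-1,2-dione | C=CC(C)(C)c1[nH]c2ccccc2c1C1=C(Cl)C(=O)C1=O | intermediate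
8 | 3-methoxy-4-[2-(2-methylbut-3-en-2-yl)-1H-indol-3-yl]cyclobut-3-ene-1,2-dione | C=CC(C)(C)c1[nH]c2ccccc2c1C1=C(OC)C(=O)C1=O | intermediate
9 | tert-butyl 3-(2-methoxy-3,4-dioxocyclobut-1-en-1-yl)-2-(2-methylbut-3-en-2-yl)-1H-indole-1-carboxylate | C=CC(C)(C)c1n(C(=O)OC(C)(C)C)c2ccccc2c1C1=C(OC)C(=O)C1=O | intermediate
10 | tert-butyl 3-formyl-1H-indole-1-carboxylate | O=Cc1cn(C(=O)OC(C)(C)C)c2ccccc12 | starting material
11 | tert-butyl 3-(2-methoxyethenyl)-1H-indole-1-carboxylate (E/Z mixture) | COC=Cc1cn(C(=O)OC(C)(C)C)c2ccccc12 | intermediate
12 | tert-butyl 3-(1,2-dibromo-2-methoxyethyl)-1H-indole-1-carboxylate (diastereomer mixture) | COC(Br)C(Br)c1cn(C(=O)OC(C)(C)C)c2ccccc12 | intermediate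
13 | tert-butyl 3-(1-bromo-2-methoxyethenyl)-1H-indole-1-carboxylate (E/Z mixture) | COC=C(Br)c1cn(C(=O)OC(C)(C)C)c2ccccc12 | intermediate
14 | {1-[1-(tert-butoxycarbonyl)-1H-indol-3-yl]-2-methoxyethenyl}lithium | [Li]C(=COC)c1cn(C(=O)OC(C)(C)C)c2ccccc12 | intermediate
15 | tert-butyl 3-(3-{1-[1-(tert-butoxycarbonyl)-1H-indol-3-yl]-2-methoxyethenyl}-3-hydroxy-2-methoxy-4-oxocyclobut-1-en-1-yl)-2-(2-methylbut-3-en-2-yl)-1H-indole-1-carboxylate (racemic, E/Z mixture) | C=CC(C)(C)c1n(C(=O)OC(C)(C)C)c2ccccc2c1C1=C(OC)C(O)(C(=COC)c2cn(C(=O)OC(C)(C)C)c3ccccc23)C1=O | intermediate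
16 | dienylketene: 4-hydroxy-3,6-dimethoxy-5-[1-(tert-butoxycarbonyl)indol-3-yl]-2-[1-(tert-butoxycarbonyl)-2-(2-methylbut-3-en-2-yl)indol-3-yl]hexa-1,3,5-trien-1-one | O=C=C(c1c(C(C)(C)C=C)n(C(=O)OC(C)(C)C)c2ccccc12)C(OC)=C(O)C(=COC)c1cn(C(=O)OC(C)(C)C)c2ccccc12 | intermediate
17 | tert-butyl 3-{4-[1-(tert-butoxycarbonyl)-1H-indol-3-yl]-2,5-dihydroxy-3,6-dimethoxyphenyl}-2-(2-methylbut-3-en-2-yl)-1H-indole-1-carboxylate | COc1c(O)c(-c2c(C(C)(C)C=C)n(C(=O)OC(C)(C)C)c3ccccc23)c(OC)c(O)c1-c1cn(C(=O)OC(C)(C)C)c2ccccc12 | intermediate
18 | tert-butyl 3-{4-[1-(tert-butoxycarbonyl)-1H-indol-3-yl]-2,5-dimethoxy-3,6-dioxocyclohexa-1,4-dien-1-yl}-2-(2-methylbut-3-en-2-yl)-1H-indole-1-carboxylate | COC1=C(c2cn(C(=O)OC(C)(C)C)c3ccccc23)C(=O)C(OC)=C(c2c(C(C)(C)C=C)n(C(=O)OC(C)(C)C)c3ccccc23)C1=O | intermediate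
19 | 2,5-dimethoxy-3-(1H-indol-3-yl)-6-[2-(2-methylbut-3-en-2-yl)-1H-indol-3-yl]cyclohexa-2,5-diene-1,4-dione | C=CC(C)(C)c1[nH]c2ccccc2c1C1=C(OC)C(=O)C(c2c[nH]c3ccccc23)=C(OC)C1=O | target

## Step count and least certain steps

Total: 9 steps. Longest linear sequence: 7 steps (1, 2, 3, 4, 7, 8, 9); steps 5 and 6 form the second branch.

**Step 8 (key step).**
- What may go wrong: the ring opening may proceed in part with the hydroxyl rotating inward, after which the ketene is captured by that hydroxyl and no carbocycle forms. The congested ketene terminus, next to the tert-alkyl-substituted indole B, may close slowly enough for ketene dimerisation to compete. In 17 a carbamate may migrate from nitrogen to the neighbouring phenol oxygen and block the oxidation.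
- Fallback (known chemistry, from 5 to 19): the quinone ring is bought instead of built. 1H-indole is added to 2,5-dichloro-1,4-benzoquinone under mineral acid catalysis with DDQ re-oxidation to give 2,5-dichloro-3-(1H-indol-3-yl)-1,4-benzoquinone F1. Compound 5 is added to F1 in the same way to give the bis-indolyl dichloroquinone F2. NaOMe in MeOH exchanges both chlorides and returns to the route at 19.

**Step 7.**
- What may go wrong: the isomer of 14 with lithium trans to the methoxy group may lose LiOMe. Proton transfer from the carbamate-activated indole C2–H may quench the vinyl anion before it adds. Some addition may occur at the other carbonyl of 9.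
- Fallback (from 10 to 19): the second methoxy group is brought in after the ring expansion, so the carbanion carries no β-leaving group. Wittig methylenation of 10 gives tert-butyl 3-ethenyl-1H-indole-1-carboxylate F3. Bromine addition and dehydrobromination with DBU give tert-butyl 3-(1-bromoethenyl)-1H-indole-1-carboxylate F4. Bromine–lithium exchange and addition to 9 give the carbinol F5. Thermolysis and Ag2O oxidation as in step 8 give the trisubstituted quinone F6. NaOMe in MeOH under air then adds methoxide at the only free ring position (β to the carbonyl that is not a vinylogous ester), re-oxidises and cleaves both carbamates, which returns to the route at 19.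

**Step 4.**
- What may go wrong: acyl transfer to a nitrogen flanked by the tert-alkyl group may be slow, and DMAP may instead add reversibly to the methoxy-bearing ring carbon.
- Fallback (from 5 to 9): the carbamate is put on before the dione exists, with the more nucleophilic N-lithio indole. n-BuLi then Boc2O on 5 give tert-butyl 2-(2-methylbut-3-en-2-yl)-1H-indole-1-carboxylate F7. NBS gives the 3-bromo compound F8. Bromine–lithium exchange with t-BuLi and addition to dimethyl squarate give the hydroxycyclobutenone F9. Trifluoroacetic anhydride followed by aqueous work-up transposes F9 to 9.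

**Step 9.**
- What may go wrong: base may decompose the electron-poor quinone, and adventitious hydroxide may hydrolyse a vinylogous ester.
- Fallback (from 15 to 19): the carbamates are removed at the hydroquinone level. 15 is heated as in step 8 to 17. NaOMe in MeOH under argon gives the free hydroquinone F10, and Ag2O then oxidises F10 to 19.

## Further compounds

F1 | step 8 | 2,5-dichloro-3-(1H-indol-3-yl)cyclohexa-2,5-diene-1,4-dione | O=C1C=C(Cl)C(=O)C(c2c[nH]c3ccccc23)=C1Cl
F2 | step 8 | 2,5-dichloro-3-(1H-indol-3-yl)-6-[2-(2-methylbut-3-en-2-yl)-1H-indol-3-yl]cyclohexa-2,5-diene-1,4-dione | O=C1C(c2c(C(C)(C)C=C)[nH]c3ccccc23)=C(Cl)C(=O)C(c2c[nH]c3ccccc23)=C1Cl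
F3 | step 7 | tert-butyl 3-ethenyl-1H-indole-1-carboxylate | C=Cc1cn(C(=O)OC(C)(C)C)c2ccccc12
F4 | step 7 | tert-butyl 3-(1-bromoethenyl)-1H-indole-1-carboxylate | C=C(Br)c1cn(C(=O)OC(C)(C)C)c2ccccc12
F5 | step 7 | tert-butyl 3-(3-{1-[1-(tert-butoxycarbonyl)-1H-indol-3-yl]ethenyl}-3-hydroxy-2-methoxy-4-oxocyclobut-1-en-1-yl)-2-(2-methylbut-3-en-2-yl)-1H-indole-1-carboxylate (racemic) | C=CC(C)(C)c1n(C(=O)OC(C)(C)C)c2ccccc2c1C1=C(OC)C(O)(C(=C)c2cn(C(=O)OC(C)(C)C)c3ccccc23)C1=O
F6 | step 7 | tert-butyl 3-{4-[1-(tert-butoxycarbonyl)-1H-indol-3-yl]-2-methoxy-3,6-dioxocyclohexa-1,4-dien-1-yl}-2-(2-methylbut-3-en-2-yl)-1H-indole-1-carboxylate | O=C1C=C(c2cn(C(=O)OC(C)(C)C)c3ccccc23)C(=O)C(OC)=C1c1c(C(C)(C)C=C)n(C(=O)OC(C)(C)C)c2ccccc12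
F7 | step 4 | tert-butyl 2-(2-methylbut-3-en-2-yl)-1H-indole-1-carboxylate | C=CC(C)(C)c1cc2ccccc2n1C(=O)OC(C)(C)C
F8 | step 4 | tert-butyl 3-bromo-2-(2-methylbut-3-en-2-yl)-1H-indole-1-carboxylate | C=CC(C)(C)c1c(Br)c2ccccc2n1C(=O)OC(C)(C)C
F9 | step 4 | tert-butyl 3-(1-hydroxy-2,3-dimethoxy-4-oxocyclobut-2-en-1-yl)-2-(2-methylbut-3-en-2-yl)-1H-indole-1-carboxylate (racemic) | C=CC(C)(C)c1n(C(=O)OC(C)(C)C)c2ccccc2c1C1(O)C(OC)=C(OC)C1=O
F10 | step 9 | 2-(1H-indol-3-yl)-3,6-dimethoxy-5-[2-(2-methylbut-3-en-2-yl)-1H-indol-3-yl]benzene-1,4-diol | COc1c(O)c(-c2c(C(C)(C)C=C)[nH]c3ccccc23)c(OC)c(O)c1-c1c[nH]c2ccccc12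
A1 | alternative 1 | 2,5-dichlorocyclohexa-2,5-diene-1,4-dione | O=C1C=C(Cl)C(=O)C=C1Cl
A2 | alternative 1 | 1H-indole | c1ccc2[nH]ccc2c1
A3 | alternative 1 | 2,5-dichloro-3-(1H-indol-3-yl)cyclohexa-2,5-diene-1,4-dione | O=C1C=C(Cl)C(=O)C(c2c[nH]c3ccccc23)=C1Cl
A4 | alternative 1 | 2,5-dichloro-3-(1H-indol-3-yl)-6-[2-(2-methylbut-3-en-2-yl)-1H-indol-3-yl]cyclohexa-2,5-diene-1,4-dione | O=C1C(c2c(C(C)(C)C=C)[nH]c3ccccc23)=C(Cl)C(=O)C(c2c[nH]c3ccccc23)=C1Cl
A5 | alternative 2 | methyl 3-(1H-indol-3-yl)-2-oxopropanoate | COC(=O)C(=O)Cc1c[nH]c2ccccc12
A6 | alternative 2 | methyl 3-[2-(2-methylbut-3-en-2-yl)-1H-indol-3-yl]-2-oxopropanoate | COC(=O)C(=O)Cc1c(C(C)(C)C=C)[nH]c2ccccc12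
A7 | alternative 2 | 2,5-dihydroxy-3-(1H-indol-3-yl)-6-[2-(2-methylbut-3-en-2-yl)-1H-indol-3-yl]cyclohexa-2,5-diene-1,4-dione | C=CC(C)(C)c1[nH]c2ccccc2c1C1=C(O)C(=O)C(c2c[nH]c3ccccc23)=C(O)C1=O
A8 | alternative 3 | {[4-(3,3-dimethylpent-4-en-1-yn-1-yl)-2,3,5,6-tetramethoxyphenyl]ethynyl}trimethylsilane | C=CC(C)(C)C#Cc1c(OC)c(OC)c(C#C[Si](C)(C)C)c(OC)c1OC
A9 | alternative 3 | 2-iodoaniline | Nc1ccccc1I
A10 | alternative 3 | 2-(2-methylbut-3-en-2-yl)-3-{2,3,5,6-tetramethoxy-4-[2-(trimethylsilyl)-1H-indol-3-yl]phenyl}-1H-indole | C=CC(C)(C)c1[nH]c2ccccc2c1-c1c(OC)c(OC)c(-c2c([Si](C)(C)C)[nH]c3ccccc23)c(OC)c1OC
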